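## Structural features

The target is a (2S)-flavan: a chroman (O1 to C8a) with a phenyl group at C2, a methoxy group at C5, a free hydroxyl at C7 and, at C8, the C2' carbon of a benzofuran. The benzofuran benzene ring is fully differentiated, with methoxy at C4', methyl at C5' and a free hydroxyl at C6', so the methyl group lies between two different oxygen substituents and O1' is para to it. The two ring systems are joined only by the C8–C2' bond, which on the chroman side is flanked by C8a–O1 and C7–OH and is therefore doubly ortho-substituted. C2 is the only stereocentre (S; O1 > phenyl > C3 > H), with no neighbouring stereocentre or functional group from which its configuration could be relayed. The fragile points are the two electron-rich phenols, the benzylic C2–O1 ether (acid ionisation, hydrogenolysis) and the C2'=C3' bond of the furan (reduction, electrophiles). The real difficulties are absolute control at the isolated C2 centre and the regiochemistry of the O/Me/O pattern of the benzofuran. The key step uses a feature of ring A: without C2, C3 and C4 it is a 2-aryl-5-methoxyresorcinol with twofold symmetry about the C8–C2' axis, so the carbons that become C4a and C6 are equivalent, as are the oxygens that become O1 and the 7-OH, and one ortho-hydroxymethylation settles all of them at once.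

## Logic of the disconnections

**22 ⇒ 21.** The O6'–Si bond is cut. O6' must be masked during the annulation, because a free 6'-OH would make C7' a second site for hydroxymethylation. A benzyl ether was considered and rejected: its hydrogenolysis would endanger the benzylic C2–O1 bond and the C2'=C3' bond. A triisopropylsilyl ether comes off with fluoride, is a weaker donor and a larger shield for C7' than a benzyl ether, and also controls the regiochemistry of the benzofuran synthesis. The forward step only needs buffered fluoride.

**21 ⇒ 16 + 17 + 18.** C4a–C4, C3–C4 and O1–C2 are cut, which removes the pyran ring and the stereocentre together. This leaves the achiral, symmetric 16 and two commodity partners, 17 and 18. The forward step must hydroxymethylate only the resorcinol ring, stop after one annulation, and let a chiral Brønsted acid choose the face of 18.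

**16 ⇒ 15.** The two O–CH2OMe bonds are cut. The free resorcinol cannot pass through organometallic steps, and the acetals also serve as directing groups. The forward cleavage must not let the released methoxymethyl cation alkylate the very nucleophilic ring, hence a thiol scavenger.

**15 ⇒ 12 + 10.** The C8–C2' bond is cut, which divides the skeleton into two aromatic halves of similar size. The forward step needs lithiation of 12 at the carbon between the two acetal oxygens (13), transfer to zinc (14), and a palladium catalyst that accepts a di-ortho-substituted arylzinc.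

**10 ⇒ 9.** The O1'–C2' bond of the furan is cut. A gem-dibromoalkene next to a free phenol gives the ring closure and the C2' bromide for the coupling in one operation. The forward step needs selective C–O coupling at the bromine cis to the arene.

**9 ⇒ 8 ⇒ 7.** The acetal O–C bond is restored and the C2'=C3' bond is cut, so C3' is traced to an aldehyde carbon. The forward olefination must work on a 2,6-dioxygenated benzaldehyde without loss of the acetal.

**7 ⇒ 5.** The C3a'–C3' bond is cut. This is where the benzofuran regiochemistry is decided: the carbon between the acetal and methoxy oxygens is flanked by two coordinating groups, the other ortho carbon by the bulky, non-coordinating silyl ether. The forward step needs ring lithiation (6) in preference to lateral lithiation of the methyl group.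

**5 ⇒ 4 ⇒ 2 ⇒ 1.** The acetal O–C bond, the C7a'–O1' bond (through the C–B bond of 3) and the O–Si bond are cut. Commercial 1 already has the methyl group flanked by a differentiated OH and OMe. The missing oxygen sits at the only ring C–H with no ortho substituent, the site of sterically controlled C–H borylation. No equivalent oxygens have to be told apart. The silyl ether must survive the boronate oxidation.

**12 ⇒ 11.** Two acetal O–C bonds are cut, leading to commercial 11.

## Other disconnections considered

Alternative 1: The furan ring of A1, (2S)-7-benzyloxy-5-methoxy-8-[4-methoxy-5-methyl-6-(triisopropylsilyloxy)benzofuran-2-yl]-2-phenylchroman, is cut at C3'–C3a' and O1'–C2'. This leads to the O-aryl ketoxime ether A2, in which an 8-acetylchroman is linked through N–O to the ring that becomes the benzofuran benzene ring.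
- **Forward step:** acid shifts A2 to its ene-hydroxylamine tautomer, a (3,3) shift forms C3'–C3a' and breaks N–O, the freed phenol oxygen adds to the imine carbon, and the nitrogen is expelled on aromatisation.
- **In favour:** no transition metal is needed, and the aryl ring needs no ortho handle. The hindered C8–C2' bond becomes an aryl–acyl bond, which an electron-rich ring accepts readily. On these two points it is the better plan.
- **Against:** the shift can end at either ortho carbon of the O-aryl ring. Only the one next to the methoxy group gives A1, and only the size of the silyl ether favours it. The cascade needs strong acid while the benzylic C2–O1 ether is already in place and can ionise with loss of configuration. C2 must be set earlier by a separate asymmetric sequence, and O7 must be benzylated, which gives up the symmetry.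
- **Comparison:** on structure, the chosen plan keeps ring A symmetric until the stereocentre is formed in the penultimate step, whereas A2 carries it through the harshest step. On mechanism, the sigmatropic cascade is of an established type and as a bond-forming event is the equal or the better of the catalytic annulation, but its regiochemistry is less secure than the chelation-controlled lithiation of 5. On step economy, the benzofuran half is shorter, but the chroman must be built and protected separately, so no overall saving is expected.

Alternative 2: In A3, 2-[(2S)-5-methoxy-2-phenyl-7-(triisopropylsilyloxy)chroman-8-yl]-5-methyl-6-(triisopropylsilyloxy)benzofuran-4-ol, the benzene ring of the benzofuran is taken apart at C7'–C7a', C4'–C5', C6'–C7' and C3a'–C4'. The precursors are the 2-furyl diazomethyl ketone A4, whose other furan α-carbon carries the chroman, and the siloxyalkyne A5, triisopropyl(prop-1-ynyloxy)silane.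
- **Forward step:** irradiation of A4 triggers a Wolff shift in which the furyl group migrates (C7'–C7a'). The furylketene adds to A5 in a (2+2) sense (C4'–C5', C6'–C7'). Heating opens the cyclobutenone to a dienylketene, whose 6π closure onto the furan β-carbon (C3a'–C4') and tautomerisation give A3.
- **In favour:** the substitution pattern is written by the reagents. The ketene carbon becomes C4' with a free hydroxyl, the oxygen-bearing alkyne carbon becomes C6' with its silyl group, and the methyl lands between them. The O4'/O6' differentiation that the chosen route enforces by directed lithiation is automatic, and on this point it is the better plan.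
- **Against:** it needs a diazoketone on an advanced chiral intermediate, a moisture-sensitive ynol ether, and photolysis of a substrate with several electron-rich chromophores. The electrocyclisation must engage a furan double bond. A3 still needs O-methylation at C4' and two desilylations, and C2 again has to come from elsewhere.
- **Comparison:** on structure, it solves the benzofuran regiochemistry best but does nothing for the stereocentre. On mechanism, a pericyclic cascade with predictable regiochemistry is the equal of the chosen key step in predictability and better in precedent of type, at the price of hazardous and demanding operations. On step economy, it is longer and more linear, with the chiral chroman carried through many steps, whereas the chosen plan is convergent and makes the stereocentre next to last.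

Alternative 3: A6, (2S)-7-benzyloxy-8-(6-benzyloxy-4-methoxy-5-methylbenzofuran-2-yl)-5-methoxy-2-phenyl-2H-chromene, is cut at C3=C4 and, one step earlier, at O1–C2. The precursor is the diene A7, an aryl (1S)-1-phenylallyl ether with a vinyl group on the future C4a.
- **Forward step:** second-generation Grubbs catalyst closes the C3=C4 bond with loss of the two terminal methylene carbons. The C2 centre, set beforehand by iridium-catalysed branched-selective allylic etherification of the phenol, is not touched. Hydrogenation of C3=C4 with hydrogenolysis of both benzyl ethers would finish the synthesis.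
- **In favour:** the stereocentre comes from an established enantioselective reaction class, and metathesis to 2H-chromenes is routine. On security of the stereocentre this is the better plan.
- **Against:** the symmetry of 16 must be broken by mono-benzylation and a vinyl group installed at C4a. The phenoxide nucleophile in the iridium step has two ortho substituents. In A6 the C2–O1 bond is both allylic and benzylic, so the final hydrogenation threatens C–O cleavage as well as the furan double bond.
- **Comparison:** on structure, the chosen plan uses the symmetry of ring A and this one destroys it. On mechanism, both form O1–C2 enantioselectively, but this one does so by a proven catalyst system and the chosen plan by an unproven one. On step economy, at least five operations follow the biaryl stage here, against two in the chosen plan.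

Key step: step 11

Assumption: the (R)-configured phosphoramide is taken to induce the (2S) configuration; if the sense of induction is the opposite, its (S)-enantiomer is used under the same conditions.

## Route

Step 1
Reactants: 1 3-methoxy-2-methylphenol
Product: 2 triisopropyl(3-methoxy-2-methylphenoxy)silane
Conditions: TIPSCl, imidazole, DMF, 25 °C
Reagents that add atoms: chlorotriisopropylsilane, SMILES CC(C)[Si](Cl)(C(C)C)C(C)C
Why: Imidazole-promoted silylation of the only hydroxyl; the triisopropylsilyl group is inert to organolithium reagents, does not direct ortho-lithiation, and is removed at the end by fluoride.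

Step 2
Reactants: 2 triisopropyl(3-methoxy-2-methylphenoxy)silane
Product: 4 3-methoxy-4-methyl-5-(triisopropylsilyloxy)phenol, via arylboronate 3 (not isolated)
Conditions: [Ir(OMe)(cod)]2 (cat.), 4,4'-di-tert-butyl-2,2'-bipyridine, B2pin2, THF, 80 °C; then NaBO3·4H2O, THF–H2O, 25 °C
Reagents that add atoms: sodium perborate (water of crystallisation omitted), SMILES [Na+].[Na+].O[B-]1(O)OO[B-](O)(O)OO1 (the new phenol oxygen); bis(pinacolato)diboron, SMILES CC1(C)OB(OC1(C)C)B1OC(C)(C)C(C)(C)O1 (boron of 3 only)
Why: Iridium-catalysed C–H borylation is sterically controlled and should take the only ring C–H without an ortho substituent, the one para to the methyl group; perborate oxidation of the C–B bond keeps the ring position and spares the aryl silyl ether.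

Step 3
Reactants: 4 3-methoxy-4-methyl-5-(triisopropylsilyloxy)phenol
Product: 5 triisopropyl[3-methoxy-5-(methoxymethoxy)-2-methylphenoxy]silane
Conditions: MOMCl, iPr2NEt, CH2Cl2, 0 to 25 °C
Reagents that add atoms: chloromethyl methyl ether, SMILES COCCl
Why: O-Alkylation of the phenol to its methoxymethyl acetal, which is the directing group for step 4.

Step 4
Reactants: 5 triisopropyl[3-methoxy-5-(methoxymethoxy)-2-methylphenoxy]silane
Product: 7 2-methoxy-6-(methoxymethoxy)-3-methyl-4-(triisopropylsilyloxy)benzaldehyde, via aryllithium 6 (not isolated)
Conditions: n-BuLi, TMEDA, THF, −20 to 0 °C; DMF, −78 to 25 °C; H2O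
Reagents that add atoms: N,N-dimethylformamide, SMILES CN(C)C=O (the formyl group); n-butyllithium, SMILES [Li]CCCC (lithium of 6 only)
Why: Directed ortho-metalation: the carbon between the acetal and methoxy oxygens is activated by two coordinating groups, while the other ortho carbon is flanked by the bulky, non-coordinating silyl ether, so lithiation should give 6; DMF then places the formyl carbon (future C3') next to the methoxy group.

Step 5
Reactants: 7 2-methoxy-6-(methoxymethoxy)-3-methyl-4-(triisopropylsilyloxy)benzaldehyde
Product: 8 [4-(2,2-dibromovinyl)-3-methoxy-5-(methoxymethoxy)-2-methylphenoxy]triisopropylsilane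
Conditions: CBr4, PPh3, Et3N, CH2Cl2, 0 °C
Reagents that add atoms: tetrabromomethane, SMILES BrC(Br)(Br)Br
Why: Ramirez dibromo-olefination (first stage of the Corey–Fuchs sequence) by the ylide from CBr4 and PPh3; triethylamine buffers the medium so that the acetal survives.

Step 6
Reactants: 8 [4-(2,2-dibromovinyl)-3-methoxy-5-(methoxymethoxy)-2-methylphenoxy]triisopropylsilane
Product: 9 2-(2,2-dibromovinyl)-3-methoxy-4-methyl-5-(triisopropylsilyloxy)phenol
Conditions: ZnBr2, n-PrSH, CH2Cl2, 0 °C
Reagents that add atoms: none
Why: Lewis-acid-assisted cleavage of the aryl methoxymethyl ether, with the thiol trapping the methoxymethyl cation; the aryl silyl ether and the dibromoalkene should be untouched under these brief, cold conditions.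

Step 7
Reactants: 9 2-(2,2-dibromovinyl)-3-methoxy-4-methyl-5-(triisopropylsilyloxy)phenol
Product: 10 2-bromo-4-methoxy-5-methyl-6-(triisopropylsilyloxy)benzofuran
Conditions: CuI (cat.), K3PO4, THF, 80 °C
Reagents that add atoms: none
Why: Copper-catalysed intramolecular Ullmann-type C–O coupling of a gem-dibromovinyl phenol: the phenoxide replaces the bromine cis to the arene and closes the furan ring (O1'–C2'), and the other bromine remains at C2'.

Step 8
Reactants: 11 5-methoxyresorcinol
Product: 12 1-methoxy-3,5-bis(methoxymethoxy)benzene
Conditions: MOMCl, iPr2NEt, CH2Cl2, 0 to 25 °C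
Reagents that add atoms: chloromethyl methyl ether, SMILES COCCl
Why: Double O-alkylation to the bis-acetal, which protects both phenols and supplies the two directing groups for step 9.

Step 9
Reactants: 12 1-methoxy-3,5-bis(methoxymethoxy)benzene; 10 2-bromo-4-methoxy-5-methyl-6-(triisopropylsilyloxy)benzofuran
Product: 15 2-[4-methoxy-2,6-bis(methoxymethoxy)phenyl]-4-methoxy-5-methyl-6-(triisopropylsilyloxy)benzofuran, via aryllithium 13 (not isolated), via arylzinc chloride 14 (not isolated)
Conditions: n-BuLi, THF, 0 °C; ZnCl2, 0 to 25 °C; then 10, Pd(OAc)2 (cat.), SPhos, THF, 60 °C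
Reagents that add atoms: n-butyllithium, SMILES [Li]CCCC (lithium of 13 only); zinc dichloride, SMILES Cl[Zn]Cl (zinc and chlorine of 14 only)
Why: Directed ortho-lithiation at the carbon between the two acetal oxygens gives 13 and transmetalation gives 14; Negishi coupling under a zerovalent palladium–SPhos catalyst, a system suited to di-ortho-substituted arylzinc reagents, forms the C8–C2' bond.

Step 10
Reactants: 15 2-[4-methoxy-2,6-bis(methoxymethoxy)phenyl]-4-methoxy-5-methyl-6-(triisopropylsilyloxy)benzofuran
Product: 16 5-methoxy-2-[4-methoxy-5-methyl-6-(triisopropylsilyloxy)benzofuran-2-yl]benzene-1,3-diol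
Conditions: ZnBr2, n-PrSH, CH2Cl2, 0 °C
Reagents that add atoms: none
Why: Cleavage of both aryl methoxymethyl ethers; the thiol intercepts the methoxymethyl cation before it can alkylate the liberated, strongly nucleophilic resorcinol ring, and the silyl ether is kept.

Step 11
Reactants: 16 5-methoxy-2-[4-methoxy-5-methyl-6-(triisopropylsilyloxy)benzofuran-2-yl]benzene-1,3-diol; 17 formaldehyde (as paraformaldehyde); 18 styrene
Product: 21 (2S)-5-methoxy-8-[4-methoxy-5-methyl-6-(triisopropylsilyloxy)benzofuran-2-yl]-2-phenylchroman-7-ol, via hydroxymethyl resorcinol 19 (not isolated), via o-quinone methide 20 (not isolated)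
Conditions: (R)-3,3'-bis(2,4,6-triisopropylphenyl)-1,1'-binaphthalene-2,2'-diyl N-triflylphosphoramide (10 mol %), paraformaldehyde (0.9 equiv), styrene (10 equiv), 5 Å MS, PhMe, 0 to 25 °C
Reagents that add atoms: none
Why: Proposed new method: the acid activates formaldehyde for Friedel–Crafts hydroxymethylation of 16 at one of its two equivalent ring carbons (C4a–C4), and ionisation of benzylic alcohol 19 with loss of water gives o-quinone methide 20 as a hydrogen-bonded ion pair with the chiral phosphoramide anion. Styrene then adds in an inverse-electron-demand hetero-Diels–Alder sense, its CH2 terminus bonding to the exocyclic methylene (C3–C4) and the phenolic oxygen closing onto the developing benzylic cation (O1–C2), which restores aromaticity. The closest known reaction types are the thermal phenol–aldehyde–alkene chroman synthesis and the chiral N-triflylphosphoramide-catalysed (4+2) addition of styrenes to o-quinone methides bearing an aryl group on the methide carbon; the asymmetric three-component version with an unsubstituted methide is not established. The pyran ring is closed by an asynchronous (4+2) cycloaddition, formally a six-membered capture of the C2 cation by O1. C2 is the only new stereocentre and its configuration must come from the catalyst alone: the anion is bound to the quinone methide oxygen, directly beside the forming O1–C2 bond, and its 2,4,6-triisopropylphenyl walls should differentiate the two faces of the styrene. Site selectivity rests on the substrate: the twofold symmetry of 16 makes both hydroxymethylation sites identical and leaves the second hydroxyl as the 7-OH, the bulky and weakly donating silyl ether shields C7' of the benzofuran, and the excess of styrene competes against arene trapping of 20. A slight deficit of formaldehyde limits a second annulation at C6, and unreacted 16 can be recycled.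

Step 12
Reactants: 21 (2S)-5-methoxy-8-[4-methoxy-5-methyl-6-(triisopropylsilyloxy)benzofuran-2-yl]-2-phenylchroman-7-ol
Product: 22 (2S)-8-(6-hydroxy-4-methoxy-5-methylbenzofuran-2-yl)-5-methoxy-2-phenylchroman-7-ol
Conditions: TBAF, AcOH, THF, 0 °C
Reagents that add atoms: none
Why: Fluoride-induced cleavage of the aryl silyl ether, buffered with acetic acid so that the electron-rich phenols are not left as free phenolates; neither the benzylic C2–O1 bond nor the furan double bond is exposed to reducing conditions, and the stereocentre is not touched.

## Compound list

1 | 3-methoxy-2-methylphenol | COc1cccc(O)c1C | starting material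
2 | triisopropyl(3-methoxy-2-methylphenoxy)silane | COc1cccc(O[Si](C(C)C)(C(C)C)C(C)C)c1C | intermediate
3 | 2-[3-methoxy-4-methyl-5-(triisopropylsilyloxy)phenyl]-4,4,5,5-tetramethyl-1,3,2-dioxaborolane | COc1cc(B2OC(C)(C)C(C)(C)O2)cc(O[Si](C(C)C)(C(C)C)C(C)C)c1C | intermediate
4 | 3-methoxy-4-methyl-5-(triisopropylsilyloxy)phenol | COc1cc(O)cc(O[Si](C(C)C)(C(C)C)C(C)C)c1C | intermediate
5 | triisopropyl[3-methoxy-5-(methoxymethoxy)-2-methylphenoxy]silane | COCOc1cc(OC)c(C)c(O[Si](C(C)C)(C(C)C)C(C)C)c1 | intermediate
6 | [2-methoxy-6-(methoxymethoxy)-3-methyl-4-(triisopropylsilyloxy)phenyl]lithium | [Li]c1c(OC)c(C)c(O[Si](C(C)C)(C(C)C)C(C)C)cc1OCOC | intermediate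
7 | 2-methoxy-6-(methoxymethoxy)-3-methyl-4-(triisopropylsilyloxy)benzaldehyde | O=Cc1c(OC)c(C)c(O[Si](C(C)C)(C(C)C)C(C)C)cc1OCOC | intermediate
8 | [4-(2,2-dibromovinyl)-3-methoxy-5-(methoxymethoxy)-2-methylphenoxy]triisopropylsilane | BrC(Br)=Cc1c(OC)c(C)c(O[Si](C(C)C)(C(C)C)C(C)C)cc1OCOC | intermediate
9 | 2-(2,2-dibromovinyl)-3-methoxy-4-methyl-5-(triisopropylsilyloxy)phenol | BrC(Br)=Cc1c(OC)c(C)c(O[Si](C(C)C)(C(C)C)C(C)C)cc1O | intermediate
10 | 2-bromo-4-methoxy-5-methyl-6-(triisopropylsilyloxy)benzofuran | COc1c(C)c(O[Si](C(C)C)(C(C)C)C(C)C)cc2oc(Br)cc12 | intermediate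
11 | 5-methoxyresorcinol | COc1cc(O)cc(O)c1 | starting material
12 | 1-methoxy-3,5-bis(methoxymethoxy)benzene | COCOc1cc(OC)cc(OCOC)c1 | intermediate
13 | [4-methoxy-2,6-bis(methoxymethoxy)phenyl]lithium | [Li]c1c(OCOC)cc(OC)cc1OCOC | intermediate
14 | chloro[4-methoxy-2,6-bis(methoxymethoxy)phenyl]zinc | Cl[Zn]c1c(OCOC)cc(OC)cc1OCOC | intermediate
15 | 2-[4-methoxy-2,6-bis(methoxymethoxy)phenyl]-4-methoxy-5-methyl-6-(triisopropylsilyloxy)benzofuran | COCOc1cc(OC)cc(OCOC)c1-c1cc2c(OC)c(C)c(O[Si](C(C)C)(C(C)C)C(C)C)cc2o1 | intermediate
16 | 5-methoxy-2-[4-methoxy-5-methyl-6-(triisopropylsilyloxy)benzofuran-2-yl]benzene-1,3-diol | COc1cc(O)c(-c2cc3c(OC)c(C)c(O[Si](C(C)C)(C(C)C)C(C)C)cc3o2)c(O)c1 | intermediate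
17 | formaldehyde (used as paraformaldehyde) | C=O | starting material
18 | styrene | C=Cc1ccccc1 | starting material
19 | 4-(hydroxymethyl)-5-methoxy-2-[4-methoxy-5-methyl-6-(triisopropylsilyloxy)benzofuran-2-yl]benzene-1,3-diol | COc1cc(O)c(-c2cc3c(OC)c(C)c(O[Si](C(C)C)(C(C)C)C(C)C)cc3o2)c(O)c1CO | intermediate
20 | 3-hydroxy-5-methoxy-6-methylidene-2-[4-methoxy-5-methyl-6-(triisopropylsilyloxy)benzofuran-2-yl]cyclohexa-2,4-dien-1-one | C=C1C(OC)=CC(O)=C(c2cc3c(OC)c(C)c(O[Si](C(C)C)(C(C)C)C(C)C)cc3o2)C1=O | intermediate
21 | (2S)-5-methoxy-8-[4-methoxy-5-methyl-6-(triisopropylsilyloxy)benzofuran-2-yl]-2-phenylchroman-7-ol | COc1cc(O)c(-c2cc3c(OC)c(C)c(O[Si](C(C)C)(C(C)C)C(C)C)cc3o2)c2c1CC[C@@H](c1ccccc1)O2 | intermediate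
22 | (2S)-8-(6-hydroxy-4-methoxy-5-methylbenzofuran-2-yl)-5-methoxy-2-phenylchroman-7-ol | COc1cc(O)c(-c2cc3c(OC)c(C)c(O)cc3o2)c2c1CC[C@@H](c1ccccc1)O2 | target

## Step count and least certain steps

Total: 12 steps. Longest linear sequence: 11 steps (steps 1 to 7, then 9, 10, 11 and 12); the second branch contributes step 8.

In the fallbacks, Bf stands for the 4-methoxy-5-methyl-6-(triisopropylsilyloxy)benzofuran-2-yl group.

**Step 11 (key step, the one step beyond known chemistry).** The most likely failure is poor facial selectivity: the methide carbon is unsubstituted, so the catalyst holds the quinone methide at one point only and the styrene may approach either face. Also likely are oligomerisation, by attack of a second resorcinol ring on 20, and a second annulation at C6. The fallback uses known reactions, sets out from 16 and returns at 21. Magnesium-mediated ortho-formylation (MgCl2, Et3N, paraformaldehyde, MeCN, reflux) should give 2,4-dihydroxy-6-methoxy-3-Bf-benzaldehyde F1, with symmetry again making the two sites identical. Wittig olefination with the stabilised ylide Ph3P=CHC(O)Ph in toluene should give (E)-3-(2,4-dihydroxy-6-methoxy-3-Bf-phenyl)-1-phenylprop-2-en-1-one F2. Transfer hydrogenation with RuCl[(R,R)-TsDPEN](p-cymene) and HCO2H–Et3N, which reduces the C=C and then the C=O bond of chalcones, should give 4-[(3R)-3-hydroxy-3-phenylpropyl]-5-methoxy-2-Bf-benzene-1,3-diol F3. Mitsunobu cyclisation (PPh3, DIAD, THF, 0 °C) then closes O1–C2 with inversion to give 21. Only the ortho hydroxyl can reach the carbinol carbon, so the ring closure is unambiguous.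

**Step 4.** The likely failure is misdirected deprotonation: lateral lithiation of the methyl group, or lithiation beside the silyl ether followed by silyl migration from oxygen to carbon. The fallback replaces directed metalation by a phenol-directed electrophilic formylation; it sets out from 4 and returns at 7. Magnesium-mediated ortho-formylation of 4 (MgCl2, Et3N, paraformaldehyde, MeCN, reflux) should give 2-hydroxy-6-methoxy-5-methyl-4-(triisopropylsilyloxy)benzaldehyde F4. The triisopropylsilyl group blocks its neighbouring carbon, and magnesium can bridge the phenoxide and methoxy oxygens. Treatment with MOMCl and iPr2NEt then gives 7.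

**Step 7.** The likely failure is incomplete ring closure, because the crowded phenoxide couples slowly and base-induced loss of HBr to a bromoalkyne competes. The fallback builds the furan ring by acid-mediated cyclisation instead of C–O coupling; it sets out from 7 and returns at 10. Wittig homologation with (methoxymethyl)triphenylphosphonium chloride and KOtBu in THF should give triisopropyl[3-methoxy-5-(methoxymethoxy)-4-(2-methoxyvinyl)-2-methylphenoxy]silane F5 as an E/Z mixture. Amberlyst-15 in MeOH at 50 °C should remove the acetal, cyclise the freed phenol onto the protonated enol ether and eliminate methanol to give 4-methoxy-5-methyl-6-(triisopropylsilyloxy)benzofuran F6. Lithiation at C2' (n-BuLi, THF, −78 °C) and quenching with 1,2-dibromotetrachloroethane then give 10.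

**Step 9.** The likely failure is slow transmetalation and reductive elimination at the di-ortho-substituted arylzinc, which lets protodemetalation and homocoupling take over. The fallback reverses the roles of the partners so that the hindered ring is the electrophile; it sets out from 12 and 10 and returns at 15. Lithiation of 12 as in step 9 and quenching with I2 should give 2-iodo-5-methoxy-1,3-bis(methoxymethoxy)benzene F7. Bromine–lithium exchange on 10 (n-BuLi, THF, −78 °C) and trapping with 2-isopropoxy-4,4,5,5-tetramethyl-1,3,2-dioxaborolane should give 2-[4-methoxy-5-methyl-6-(triisopropylsilyloxy)benzofuran-2-yl]-4,4,5,5-tetramethyl-1,3,2-dioxaborolane F8. Suzuki–Miyaura coupling of F7 and F8 (Pd(OAc)2, SPhos, K3PO4, toluene–H2O, 80 °C) then gives 15.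

## Further compounds

F1 | step 11 | 2,4-dihydroxy-6-methoxy-3-[4-methoxy-5-methyl-6-(triisopropylsilyloxy)benzofuran-2-yl]benzaldehyde | COc1cc(O)c(-c2cc3c(OC)c(C)c(O[Si](C(C)C)(C(C)C)C(C)C)cc3o2)c(O)c1C=O
F2 | step 11 | (E)-3-{2,4-dihydroxy-6-methoxy-3-[4-methoxy-5-methyl-6-(triisopropylsilyloxy)benzofuran-2-yl]phenyl}-1-phenylprop-2-en-1-one | COc1cc(O)c(-c2cc3c(OC)c(C)c(O[Si](C(C)C)(C(C)C)C(C)C)cc3o2)c(O)c1/C=C/C(=O)c1ccccc1
F3 | step 11 | 4-[(3R)-3-hydroxy-3-phenylpropyl]-5-methoxy-2-[4-methoxy-5-methyl-6-(triisopropylsilyloxy)benzofuran-2-yl]benzene-1,3-diol | COc1cc(O)c(-c2cc3c(OC)c(C)c(O[Si](C(C)C)(C(C)C)C(C)C)cc3o2)c(O)c1CC[C@@H](O)c1ccccc1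
F4 | step 4 | 2-hydroxy-6-methoxy-5-methyl-4-(triisopropylsilyloxy)benzaldehyde | O=Cc1c(OC)c(C)c(O[Si](C(C)C)(C(C)C)C(C)C)cc1O
F5 | step 7 | triisopropyl[3-methoxy-5-(methoxymethoxy)-4-(2-methoxyvinyl)-2-methylphenoxy]silane (E/Z mixture) | COC=Cc1c(OC)c(C)c(O[Si](C(C)C)(C(C)C)C(C)C)cc1OCOC
F6 | step 7 | 4-methoxy-5-methyl-6-(triisopropylsilyloxy)benzofuran | COc1c(C)c(O[Si](C(C)C)(C(C)C)C(C)C)cc2occc12
F7 | step 9 | 2-iodo-5-methoxy-1,3-bis(methoxymethoxy)benzene | COCOc1cc(OC)cc(OCOC)c1I
F8 | step 9 | 2-[4-methoxy-5-methyl-6-(triisopropylsilyloxy)benzofuran-2-yl]-4,4,5,5-tetramethyl-1,3,2-dioxaborolane | COc1c(C)c(O[Si](C(C)C)(C(C)C)C(C)C)cc2oc(B3OC(C)(C)C(C)(C)O3)cc12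
A1 | alternative 1 | (2S)-7-benzyloxy-5-methoxy-8-[4-methoxy-5-methyl-6-(triisopropylsilyloxy)benzofuran-2-yl]-2-phenylchroman | COc1cc(OCc2ccccc2)c(-c2cc3c(OC)c(C)c(O[Si](C(C)C)(C(C)C)C(C)C)cc3o2)c2c1CC[C@@H](c1ccccc1)O2
A2 | alternative 1 | 1-[(2S)-7-benzyloxy-5-methoxy-2-phenylchroman-8-yl]ethanone O-[3-methoxy-4-methyl-5-(triisopropylsilyloxy)phenyl]oxime | COc1cc(OCc2ccccc2)c(C(C)=NOc2cc(OC)c(C)c(O[Si](C(C)C)(C(C)C)C(C)C)c2)c2c1CC[C@@H](c1ccccc1)O2
A3 | alternative 2 | 2-[(2S)-5-methoxy-2-phenyl-7-(triisopropylsilyloxy)chroman-8-yl]-5-methyl-6-(triisopropylsilyloxy)benzofuran-4-ol | COc1cc(O[Si](C(C)C)(C(C)C)C(C)C)c(-c2cc3c(O)c(C)c(O[Si](C(C)C)(C(C)C)C(C)C)cc3o2)c2c1CC[C@@H](c1ccccc1)O2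
A4 | alternative 2 | 2-diazo-1-{5-[(2S)-5-methoxy-2-phenyl-7-(triisopropylsilyloxy)chroman-8-yl]furan-2-yl}ethanone | COc1cc(O[Si](C(C)C)(C(C)C)C(C)C)c(-c2ccc(C(=O)C=[N+]=[N-])o2)c2c1CC[C@@H](c1ccccc1)O2
A5 | alternative 2 | triisopropyl(prop-1-ynyloxy)silane | CC#CO[Si](C(C)C)(C(C)C)C(C)C
A6 | alternative 3 | (2S)-7-benzyloxy-8-(6-benzyloxy-4-methoxy-5-methylbenzofuran-2-yl)-5-methoxy-2-phenyl-2H-chromene | COc1cc(OCc2ccccc2)c(-c2cc3c(OC)c(C)c(OCc4ccccc4)cc3o2)c2c1C=C[C@@H](c1ccccc1)O2
A7 | alternative 3 | 6-benzyloxy-2-{2-benzyloxy-5-ethenyl-4-methoxy-6-[(1S)-1-phenylprop-2-enyloxy]phenyl}-4-methoxy-5-methylbenzofuran | COc1cc(OCc2ccccc2)c(-c2cc3c(OC)c(C)c(OCc4ccccc4)cc3o2)c(O[C@@H](C=C)c2ccccc2)c1C=C
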